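All runs were generated by integration on assumed constants, and the scatter is random.

At 20.0 d the ash run held more other capture product than target, 49.1% against 34.1%, while the maple run at 20.0 d held less, 18.4% against 52.3%. Second nucleophile was charged at 32 mM in ash and 8 mM in maple, with the other charges equal, so I started from your hunch that the ratio follows that charge.

common to all: substrate 20 mM

| run | first nucleophile | second nucleophile | remark | time |
|---|---|---|---|---|
| maple | 20 mM | 8 mM | run made earlier |  |
| ash | 20 mM | 32 mM | run made earlier |  |
| flask | 20.0 mM | 16.0 mM |  | 15 d |

| run | time / d | other capture product / % | target / % |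
|---|---|---|---|
| maple | 5.00 | 14.7 | 40.9 |
| maple | 10.0 | 17.9 | 49.0 |
| maple | 15.0 | 18.5 | 51.4 |
| maple | 20.0 | 18.4 | 52.3 |
| ash | 1.25 | 15.0 | 11.0 |
| ash | 3.00 | 28.9 | 20.8 |
| ash | 8.00 | 44.7 | 31.0 |
| ash | 20.0 | 49.1 | 34.1 |

(each reading ± 0.3 percentage points)

- ratio of other capture product to target at 5.0 h
- ratio of other capture product to target at 40 h
- ratio of other capture product to target at 15 d
- which of other capture product and target there is more of at 15 d

- the numbers in the tables scatter by 0.3 percentage points (one standard deviation)

I divided the ratio of other capture product to target by [second nucleophile]/[first nucleophile] as charged. The earliest reading of each run gave 0.852 for ash and 0.899 for maple, and I took their mean, 0.875, as the capture ratio per charge, the usual selectivity factor. For your flask I multiplied it by 16.0 mM/20.0 mM and got 0.700, so I put target ahead.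

The forecast, made from the same runs, gave 0.68 at 5.0 h, 0.69 at 40 h and 0.71 at 15 d, with target in the lead, reading the runs as “kinetic competition for one species, with no sign of product interconversion”. Its factor was 0.85, so its early ratio stood a little below mine.

    substrate → intermediate (k = 3.50 × 10⁻⁶ s⁻¹)
    first nucleophile + intermediate → target (k = 0.00790 M⁻¹ s⁻¹)
    second nucleophile + intermediate → other capture product (k = 0.00690 M⁻¹ s⁻¹)
    intermediate → solvolysis product (k = 6.10 × 10⁻⁵ s⁻¹)
    substrate + intermediate → side product (k = 2.00 × 10⁻⁴ M⁻¹ s⁻¹)

The forecast held: the flask gave 0.700 at 5.0 h, 0.707 at 40 h and 0.722 at 15 d, with target at 43.8% against 31.6% of other capture product. The flask also held 22.2% of solvolysis product at 15.0 d, and that step made no difference worth counting to the ratio at that time. For the neighbour charged with 64 mM of second nucleophile, the capture ratio per charge of 0.875 gives 2.80. That neighbour gave 2.84 at 15 d, holding 65.2% of other capture product against 23.0% of target.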